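The data are simulated with made-up constants; noise was put on by code.

The substrate still left at the last reading of each earlier run was my starting point, and the question for it was whether the 6.0 min stop on Saturday's and Tuesday's flasks could stand or had to be lengthened, given that I wanted to know what would lead at that stop.

| flask | substrate | partner | second reagent | third reagent | temperature | remark | time |
|---|---|---|---|---|---|---|---|
| green | 0.14 M | 1.1 equiv | 1.2 equiv | 4 equiv | 22 °C | run made earlier |  |
| teal | 0.22 M | 1.1 equiv | 1.2 equiv | 4 equiv | 37 °C | run made earlier |  |
| Saturday's | 0.29 M | 1.10 equiv | 1.20 equiv | 4.00 equiv | 25 °C |  | 6.0 min |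
| Tuesday's | 0.29 M | 1.10 equiv | 1.20 equiv | 4.00 equiv | 33 °C |  | 6.0 min |

green run (percent of the substrate charged)

| time / min | side product B / % | substrate / % | intermediate B / % | target / % |
|---|---|---|---|---|
| 0.250 | 0.3 | 97.8 | 0 | 1.3 |
| 0.500 | 0.1 | 95.9 | 0.9 | 0 |
| 1.00 | 0.8 | 94.4 | 1.6 | 0.1 |
| 2.00 | 0 | 87.1 | 6.0 | 0 |
| 4.00 | 3.4 | 79.2 | 12.4 | 1.8 |

teal run (percent of the substrate charged)

| time / s | side product B / % | substrate / % | intermediate B / % | target / % |
|---|---|---|---|---|
| 10.0 | 0 | 95.8 | 2.9 | 0.8 |
| 15.0 | 0.6 | 94.8 | 1.6 | 0 |
| 30.0 | 1.8 | 88.4 | 5.6 | 1.8 |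
| 60.0 | 4.4 | 79.8 | 12.3 | 0.8 |
| 120 | 7.0 | 66.1 | 17.2 | 6.1 |

(readings scatter by 1 percentage point)

- the analysis behind the earlier runs scatters by 1 percentage point, standard deviation
- candidate steps: substrate + partner -> intermediate A; second reagent + intermediate A -> intermediate B; third reagent + intermediate B -> target; substrate + second reagent -> side product A; intermediate A -> side product B

1. which of these there is most of at the end, counted by the substrate in it, Saturday's (side product B / substrate / target / intermediate B)
2. which of these there is most of at the end, counted by the substrate in it, Tuesday's (side product B / substrate / target / intermediate B)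
3. how much there is at the end of the one of these that leads, in percent of the substrate charged: Saturday's
4. how much there is at the end of the one of these that leads, in percent of the substrate charged: Tuesday's

The substrate is the limiting reagent against the partner at 1.10 equiv, so I reckoned with the fraction left, f, and not with any product. If the two are used one for one, with q equivalents of partner, then f = (q − 1) / (q·exp(k[substrate](q − 1)t) − 1), with [substrate] as charged. Solved for k, the green run's last reading gave 0.421 M⁻¹ min⁻¹ and the teal run's gave 1.04 M⁻¹ min⁻¹, both readings with the scatter stated. I interpolated ln k in temperature between them. That gave 0.504 M⁻¹ min⁻¹ for Saturday's flask and, for Tuesday's, the pair constant, the k that carries the fraction left of substrate at 33 °C: 0.815 M⁻¹ min⁻¹.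

So I expected f of 49.8% on Saturday's flask and 37.4% on Tuesday's. A product overtakes the substrate when it holds more than f/(1 − f) of what has reacted. That is 0.991 for Saturday's flask, and the green run's intermediate B read 0.596, less. For Tuesday's flask it is 0.597, and the teal run's intermediate B read 0.507, less again. I therefore left the charges and the time as they stood and counted on substrate leading in both.

The forecast gave 50% and 38%, the second slightly above my figure: “Substrate therefore still leads in both runs.”

Substrate led with 48.2% on Saturday's flask and 34.7% on Tuesday's, where target held 0.362 of what had reacted, less than the 0.531 that f/(1 − f) gives with the substrate Tuesday's flask actually held. The pair constant 0.815 M⁻¹ min⁻¹ had put Tuesday's flask 2.7 percentage points above what it gave.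

    substrate + partner → intermediate A (k = 0.00780 M⁻¹ s⁻¹, Ea = 46.0 kJ mol⁻¹)
    second reagent + intermediate A → intermediate B (k = 0.120 M⁻¹ s⁻¹, Ea = 58.0 kJ mol⁻¹)
    third reagent + intermediate B → target (k = 0.00150 M⁻¹ s⁻¹, Ea = 66.0 kJ mol⁻¹)
    substrate + second reagent → side product A (k = 6.70 × 10⁻⁴ M⁻¹ s⁻¹, Ea = 53.0 kJ mol⁻¹)
    intermediate A → side product B (k = 0.00580 s⁻¹, Ea = 84.0 kJ mol⁻¹)
    (constants at 25 °C)

On a neighbour of Tuesday's charged with 0.12 M of substrate, at the same equivalents, temperature and time, 0.815 M⁻¹ min⁻¹ gives f = 60.1%. That flask held 58.5%.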